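The numbers in the tables are calculated with made-up constants; scatter was added.

| flask | substrate | reagent | remark | time |
|---|---|---|---|---|
| Tuesday's | 0.32 M | 0.324 M | run made earlier |  |
| Wednesday's | 1.8 M | 0.324 M | run made earlier |  |
| dawn | 0.40 M | 0.324 M |  | 10 h |
| dusk | 1.0 M | 0.324 M |  | 10 h |
| noon | 3.0 M | 0.324 M |  | 10 h |

| run | time / h | mono adduct / % | bis adduct / % |
|---|---|---|---|
| Tuesday's | 0.250 | 10.7 | 0.4 |
| Tuesday's | 0.833 | 19.1 | 2.6 |
| Tuesday's | 1.33 | 20.7 | 2.4 |
| Tuesday's | 2.00 | 20.5 | 4.3 |
| Tuesday's | 3.00 | 20.4 | 6.1 |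
| Tuesday's | 4.00 | 19.9 | 5.9 |
| Tuesday's | 5.00 | 19.3 | 6.2 |
| Wednesday's | 0.667 | 11.1 | 0.7 |
| Wednesday's | 1.33 | 11.7 | 1.2 |
| Wednesday's | 2.00 | 11.7 | 0.7 |
| Wednesday's | 3.00 | 11.1 | 0.7 |
| Wednesday's | 4.00 | 10.3 | 0.3 |
| Wednesday's | 5.00 | 9.6 | 0.7 |

(scatter of a reading: 0.5 percentage points)

- share of mono adduct in all that became mono adduct or bis adduct or tris adduct or over-reaction product or side product for dawn, dusk, noon, in this order
- the course of these numbers from the first flask to the last (hardly changes / rises all the way / rises, then falls / falls all the way / falls, then rises)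

- in percentages every species weighs as the substrate in it: one side product counts as two
- the numbers in the tables scatter by 0.5 percentage points (one standard deviation)
- "hardly changes" means that all values lie within two and a half points (for a concentration: within two and a half percent of the largest)

If mono adduct falls while bis adduct stays flat, read that tail first. Take Wednesday's run. Mono adduct goes from 11.7 % at 2.00 h to 9.6 % at 5.00 h, and bis adduct stays near 0.7 %. Treat this fall as pseudo-first-order in mono adduct, with a rate proportional to the substrate charge c. Take the logarithmic slope and divide by c: λ = 0.0366 M⁻¹ h⁻¹. Call λ the tail constant, the fractional loss of mono adduct per hour per unit of substrate charged. It is a reading, and each end carries a scatter of 0.5 percentage points.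

How much mono adduct survives from 2.00 h to 10 h? Use f = exp(−λcΔt), with Δt that span. Noon gives 0.415, dusk 0.746, dawn 0.889.

What does that do to the share? Assume the lost mono adduct becomes side product, which counts double. The share is then f/(2 − f): noon 26.2 %, dusk 59.5 %, dawn 80.1 %.

What else competes at low substrate? At 5.00 h in Tuesday's run, mono adduct is 0.757 of mono plus bis adduct. Apply that to dawn and my estimate is 60.6 %. Dusk stands at 59.5 % before any bis adduct. My row falls.

The forecast says 63 %, 53 %, 22 %, falls all the way: “The decline scales with substrate”. Mine differs in its numbers, not in its direction.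

The flask gives 37.4 %, 45.6 %, 20.1 %: rises, then falls.

    substrate + mono adduct → side product (k = 0.00130 M⁻¹ min⁻¹)
    substrate + reagent → mono adduct + by-product (k = 0.0320 M⁻¹ min⁻¹)
    reagent + bis adduct → tris adduct + by-product (k = 0.0410 M⁻¹ min⁻¹)
    reagent + mono adduct → bis adduct + by-product (k = 0.0170 M⁻¹ min⁻¹)
    reagent + mono adduct → over-reaction product (k = 0.0290 M⁻¹ min⁻¹)
    substrate ⇌ dormant form (K = 0.950, k = 0.0200 min⁻¹)

At 10.0 h, dawn holds 17.5 % over-reaction product beside 18.7 % mono adduct. Now use λ from 5.00 h to 10 h. At noon it gives a survival of 0.577, and mono adduct goes from 5.25 % to 3.15 %, a ratio of 0.600. At dusk it gives 0.833, and mono adduct goes from 15.4 % at 5.00 h to 13.4 % at 10.0 h, a ratio of 0.870.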